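A direct plan would form the C7–C8 bond by an auxiliary-controlled boron syn-aldol reaction between the N-(aryloxyacetyl)oxazolidinone A1, which carries a silylated sinapyl alcohol side chain, and O-silylated vanillin A2. It would then cleave the auxiliary from aldol imide A3 with hydride and remove both silyl groups. Its weakest steps would be:
- the protecting-group and auxiliary handling around A1 (silylation, ester hydrolysis, auxiliary loading, final desilylation), which would add length without complexity;
- the aldol addition itself, which would need a stoichiometric auxiliary and Bu2BOTf and would pit a hindered 2,6-dimethoxyaryloxy enolate against an electron-rich aldehyde;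
- the reductive auxiliary removal from A3, where retro-aldol cleavage and attack at the ring carbonyl would compete.

The route rests on the C8–O4′ ether bond and the C7–H bond, not on C7–C8. In racemic keto ester 13, made by O-alkylation of methyl sinapate with an α-bromo-β-keto ester, C8–H lies between the C7 aryl ketone, the C9 ester and the aryloxy oxygen, so the two enantiomers interconvert freely. One asymmetric transfer hydrogenation under dynamic kinetic resolution funnels both into the single syn (2S,3R) hydroxy ester, setting the C7/C8 pair (7R,8R) catalytically. No auxiliary is loaded or cleaved and no silyl group is needed; because both side chains stay at the ester level, one hydride treatment delivers C9–OH, the allylic alcohol and the free phenol together.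

Key step: step 6

Numbering used: C7 is the benzylic carbinol carbon, C8 the aryloxy-bearing carbon, C9 the CH2OH carbon, and O4′ the phenolic oxygen of the syringyl ring.

Assumption: the (S,S)-TsDPEN complex is taken to deliver hydride to the aryl ketone in its usual sense, which here gives the 3R carbinol; if the opposite sense were found, the (R,R)-complex would be used with no other change.

**Step 1**
Reactants: 1 vanillic acid; 2 pivaloyl chloride
Product: 3 3-methoxy-4-(pivaloyloxy)benzoic acid
Conditions: NaOH (2.05 equiv), 2 (1.1 equiv), THF/H2O, 0 °C; then 1 M HCl to pH 2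
Reagents that add atoms: pivaloyl chloride, CC(C)(C)C(=O)Cl
Why: Schotten–Baumann O-acylation, in which the phenoxide of the dianion is far more nucleophilic than the carboxylate; the aryl pivalate masks the phenol, keeps the later aryl ketone electrophilic and is removed by the final hydride step.

**Step 2**
Reactants: 3 3-methoxy-4-(pivaloyloxy)benzoic acid; 4 potassium ethyl malonate
Product: 7 ethyl 3-[3-methoxy-4-(pivaloyloxy)phenyl]-3-oxopropanoate, via 3-methoxy-4-(pivaloyloxy)benzoyl chloride 5 (not isolated), via ethyl hydrogen 2-[3-methoxy-4-(pivaloyloxy)benzoyl]malonate 6 (not isolated)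
Conditions: (COCl)2 (1.3 equiv), DMF (cat.), CH2Cl2, 0 °C → rt, evaporate; then 4 (2.0 equiv), MgCl2 (2.5 equiv), Et3N (3.0 equiv), MeCN, 0 °C → rt; 1 M HCl
Reagents that add atoms: potassium ethyl malonate, CCOC(=O)CC(=O)[O-].[K+]
Why: Acid chloride formation followed by magnesium-mediated C-acylation of the malonate half-ester and decarboxylation on acidification (Masamune–Brooks type β-keto ester synthesis), conditions mild enough for the aryl pivalate.

**Step 3**
Reactants: 7 ethyl 3-[3-methoxy-4-(pivaloyloxy)phenyl]-3-oxopropanoate; 8 N-bromosuccinimide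
Product: 9 ethyl 2-bromo-3-[3-methoxy-4-(pivaloyloxy)phenyl]-3-oxopropanoate (racemic)
Conditions: 8 (1.02 equiv), TsOH·H2O (10 mol %), CH2Cl2, 0 °C → rt
Reagents that add atoms: N-bromosuccinimide, O=C1CCC(=O)N1Br
Why: Acid-catalysed electrophilic α-bromination of the enol of the 1,3-dicarbonyl unit; the acylated, ketone-bearing ring is too deactivated to compete.

**Step 4**
Reactants: 10 sinapic acid; 11 methanol
Product: 12 methyl (E)-3-(4-hydroxy-3,5-dimethoxyphenyl)prop-2-enoate (methyl sinapate)
Conditions: MeOH, H2SO4 (cat.), reflux
Reagents that add atoms: methanol, CO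
Why: Fischer esterification, which stores the future allylic alcohol as a conjugated ester that is inert until the last step and leaves the E-alkene untouched.

**Step 5**
Reactants: 9 ethyl 2-bromo-3-[3-methoxy-4-(pivaloyloxy)phenyl]-3-oxopropanoate; 12 methyl sinapate
Product: 13 ethyl 2-{2,6-dimethoxy-4-[(E)-3-methoxy-3-oxoprop-1-enyl]phenoxy}-3-[3-methoxy-4-(pivaloyloxy)phenyl]-3-oxopropanoate (racemic)
Conditions: K2CO3 (1.5 equiv), 12 (1.05 equiv), acetone, 0 °C → rt
Reagents that add atoms: none
Why: Williamson ether synthesis (SN2) at the doubly carbonyl-activated bromide by the only phenoxide present, whose ortho and para carbons are blocked, forms the C8–O4′ bond; the product is deliberately racemic and enolisable.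

**Step 6**
Reactants: 13 the racemic α-aryloxy-β-keto ester
Product: 14 ethyl (2S,3R)-2-{2,6-dimethoxy-4-[(E)-3-methoxy-3-oxoprop-1-enyl]phenoxy}-3-hydroxy-3-[3-methoxy-4-(pivaloyloxy)phenyl]propanoate
Conditions: RuCl[(S,S)-TsDPEN](p-cymene) (2 mol %), HCO2H/Et3N 5:2 (5 equiv HCO2H), CH2Cl2, 30 °C
Reagents that add atoms: none
Why: The 16-electron Ru amide takes hydride and proton from formic acid, and the resulting Ru–H/N–H pair passes both to the C7 ketone through a six-membered outer-sphere transition state without metal–substrate binding (Noyori–Ikariya asymmetric transfer hydrogenation run as a dynamic kinetic resolution, the closest precedent being the syn-selective reduction of α-alkoxy-β-keto esters); no ring is closed. C7 is set by the catalyst: the aryl group of the ketone lies against the η6-cymene (CH/π contact), so the (S,S)-ligand should deliver hydride to the face that gives the 3R carbinol, which is 7R in the target. C8 is set by relative rate: the enantiomers of 13 interconvert through the enol under Et3N, and only the 2S enantiomer can place its C–OAr bond anti to the incoming hydride with the small hydrogen on the side of approach (polar Felkin–Anh), so the syn (2S,3R) ester should form and, lacking the ketone, should no longer epimerise. The step needs racemisation faster than reduction, syn over anti, and ketone over conjugated ester. The first is secured by the C8–H flanked by ketone, ester and aryloxy oxygen, the second by the bulky, electronegative 2,6-dimethoxyaryloxy group, which reinforces the antiperiplanar preference. The third is secured by the weakly hydridic Ru–H, which leaves cinnamates and pivalates alone, while the para-pivaloyloxy group keeps the ketone electrophilic.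

**Step 7**
Reactants: 14 the syn hydroxy ester
Product: 15 (1R,2R)-1-(4-hydroxy-3-methoxyphenyl)-2-{4-[(E)-3-hydroxyprop-1-enyl]-2,6-dimethoxyphenoxy}propane-1,3-diol (target)
Conditions: iBu2AlH (10 equiv), CH2Cl2/toluene, −78 → 0 °C; aq. KNaC4H4O6 (potassium sodium tartrate), neutral work-up
Reagents that add atoms: none
Why: Global ester reduction with iBu2AlH: the saturated ester gives the C9 primary alcohol, the conjugated ester is reduced 1,2 to the E-allylic alcohol and the aryl pivalate is cleaved reductively to the phenol, while C7 and C8 stay bound as aluminium alkoxide and hemiacetal at low temperature and so should not epimerise.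

**Compound list**
1 | vanillic acid (4-hydroxy-3-methoxybenzoic acid) | COc1cc(C(=O)O)ccc1O | starting material
2 | pivaloyl chloride | CC(C)(C)C(=O)Cl | starting material
3 | 3-methoxy-4-(pivaloyloxy)benzoic acid | COc1cc(C(=O)O)ccc1OC(=O)C(C)(C)C | intermediate
4 | potassium ethyl malonate | CCOC(=O)CC(=O)[O-].[K+] | starting material
5 | 3-methoxy-4-(pivaloyloxy)benzoyl chloride | COc1cc(C(=O)Cl)ccc1OC(=O)C(C)(C)C | intermediate (not isolated)
6 | ethyl hydrogen 2-[3-methoxy-4-(pivaloyloxy)benzoyl]malonate | CCOC(=O)C(C(=O)O)C(=O)c1ccc(OC(=O)C(C)(C)C)c(OC)c1 | intermediate (not isolated)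
7 | ethyl 3-[3-methoxy-4-(pivaloyloxy)phenyl]-3-oxopropanoate | CCOC(=O)CC(=O)c1ccc(OC(=O)C(C)(C)C)c(OC)c1 | intermediate
8 | N-bromosuccinimide | O=C1CCC(=O)N1Br | starting material
9 | ethyl 2-bromo-3-[3-methoxy-4-(pivaloyloxy)phenyl]-3-oxopropanoate (racemic) | CCOC(=O)C(Br)C(=O)c1ccc(OC(=O)C(C)(C)C)c(OC)c1 | intermediate
10 | sinapic acid ((E)-3-(4-hydroxy-3,5-dimethoxyphenyl)prop-2-enoic acid) | COc1cc(/C=C/C(=O)O)cc(OC)c1O | starting material
11 | methanol | CO | starting material
12 | methyl (E)-3-(4-hydroxy-3,5-dimethoxyphenyl)prop-2-enoate (methyl sinapate) | COC(=O)/C=C/c1cc(OC)c(O)c(OC)c1 | intermediate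
13 | ethyl 2-{2,6-dimethoxy-4-[(E)-3-methoxy-3-oxoprop-1-enyl]phenoxy}-3-[3-methoxy-4-(pivaloyloxy)phenyl]-3-oxopropanoate (racemic) | CCOC(=O)C(Oc1c(OC)cc(/C=C/C(=O)OC)cc1OC)C(=O)c1ccc(OC(=O)C(C)(C)C)c(OC)c1 | intermediate
14 | ethyl (2S,3R)-2-{2,6-dimethoxy-4-[(E)-3-methoxy-3-oxoprop-1-enyl]phenoxy}-3-hydroxy-3-[3-methoxy-4-(pivaloyloxy)phenyl]propanoate | COc1cc([C@@H](O)[C@@H](C(=O)OCC)Oc2c(OC)cc(/C=C/C(=O)OC)cc2OC)ccc1OC(=O)C(C)(C)C | intermediate
15 | (1R,2R)-1-(4-hydroxy-3-methoxyphenyl)-2-{4-[(E)-3-hydroxyprop-1-enyl]-2,6-dimethoxyphenoxy}propane-1,3-diol | COc1cc([C@@H](O)[C@@H](CO)Oc2c(OC)cc(/C=C/CO)cc2OC)ccc1O | target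

Total step count: 7. Longest linear sequence: 6 (steps 1, 2, 3, 5, 6, 7).

**Steps most likely to fail**

Step 6. The 2,6-dimethoxyaryloxy group is much larger than the alkoxy groups of the precedents, so hydride transfer could be slow, the syn/anti preference could erode, or racemisation could lag behind reduction and lower the enantiomeric purity. In that case stereocontrol would be moved from the small-molecule catalyst to an enzyme pocket. Compound 13 would be reduced by an NADPH-dependent ketoreductase (short-chain dehydrogenase/reductase class; cofactor recycled with glucose and glucose dehydrogenase; phosphate buffer pH 7–7.5 with DMSO cosolvent, 30 °C), a panel being screened for the syn (2S,3R) product. Racemisation of 13 is spontaneous at this pH, so the reduction would remain dynamic. The fallback sets out from 13, comes back to the route at 14 and makes no new compound (F0).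

Step 5. SN2 attack at the secondary carbon by the doubly ortho-substituted phenoxide could be slow enough for enolisation of the bromide, bromine transfer and self-condensation to take over. The C8–O bond would then be made by carbenoid O–H insertion. From 7, Regitz diazo transfer (4-acetamidobenzenesulfonyl azide, Et3N, MeCN, 0 °C → rt) would give ethyl 2-diazo-3-[3-methoxy-4-(pivaloyloxy)phenyl]-3-oxopropanoate F1. Its decomposition by Rh2(OAc)4 (1 mol %) in the presence of 12 (ClCH2CH2Cl, 60 °C) should give 13 through an oxonium ylide and proton shift, a process little affected by ortho substituents and indifferent to the electron-poor cinnamate double bond. The fallback sets out from 7 and comes back to the route at 13.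

Step 7. The hindered saturated ester could be reduced incompletely at low temperature, and warming to force it could cause conjugate reduction or loss of the benzylic C7–O bond through a quinone methide once the aluminium phenoxide is unmasked. The reductions would then be separated. NaBH4 (THF/EtOH, 0 °C → rt) should reduce only the α-aryloxy-β-hydroxy ester of 14, assisted by the neighbouring hydroxyl, to give methyl (E)-3-[4-({(1R,2R)-1,3-dihydroxy-1-[3-methoxy-4-(pivaloyloxy)phenyl]propan-2-yl}oxy)-3,5-dimethoxyphenyl]prop-2-enoate F2. The conjugated ester and the aryl pivalate, both fast with iBu2AlH, would then be reduced at −78 °C without warming. The fallback sets out from 14 and comes back to the route at 15.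

**Further compounds**
F0 | step 6 | none | none
F1 | step 5 | ethyl 2-diazo-3-[3-methoxy-4-(pivaloyloxy)phenyl]-3-oxopropanoate | CCOC(=O)C(=[N+]=[N-])C(=O)c1ccc(OC(=O)C(C)(C)C)c(OC)c1
F2 | step 7 | methyl (E)-3-[4-({(1R,2R)-1,3-dihydroxy-1-[3-methoxy-4-(pivaloyloxy)phenyl]propan-2-yl}oxy)-3,5-dimethoxyphenyl]prop-2-enoate | COc1cc([C@@H](O)[C@@H](CO)Oc2c(OC)cc(/C=C/C(=O)OC)cc2OC)ccc1OC(=O)C(C)(C)C
A1 | direct plan | (S)-4-benzyl-3-(2-{4-[(E)-3-(tert-butyldimethylsilyloxy)prop-1-enyl]-2,6-dimethoxyphenoxy}acetyl)oxazolidin-2-one | O=C(COc1c(OC)cc(/C=C/CO[Si](C)(C)C(C)(C)C)cc1OC)N1C(=O)OC[C@@H]1Cc1ccccc1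
A2 | direct plan | 3-methoxy-4-(triisopropylsilyloxy)benzaldehyde | COc1cc(C=O)ccc1O[Si](C(C)C)(C(C)C)C(C)C
A3 | direct plan | (S)-4-benzyl-3-[(2S,3R)-2-{4-[(E)-3-(tert-butyldimethylsilyloxy)prop-1-enyl]-2,6-dimethoxyphenoxy}-3-hydroxy-3-[3-methoxy-4-(triisopropylsilyloxy)phenyl]propanoyl]oxazolidin-2-one | COc1cc([C@@H](O)[C@@H](C(=O)N2C(=O)OC[C@@H]2Cc2ccccc2)Oc2c(OC)cc(/C=C/CO[Si](C)(C)C(C)(C)C)cc2OC)ccc1O[Si](C(C)C)(C(C)C)C(C)C
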